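Remark on conventions and one assumption: positions carry daucane numbers (C1 quaternary methyl carbon, C2 and C3 ring methylenes, C4 carbinol with isopropyl, C5 ring-fusion CH, C6 ester carbinol, C8=C9 alkene); β is the face of the C1 methyl and α the face of H5. Commercial 3,4-dimethoxybenzoyl chloride is assumed as the activated form of veratric acid.

## Analysis of the target

Target 24 is the 3,4-dimethoxybenzoate of a daucane diol: a hydroazulene in which a cyclopentane (C1 to C5) is trans-fused to a cycloheptene (C5, C6, C7, C8, C9, C10, C1) that carries a methyl group on C8 and the C8=C9 alkene. The four stereocentres C1, C4, C5 and C6 are contiguous around C5. The C1 methyl and the C4 hydroxyl sit on the β face; H5, the isopropyl group and the C6 oxygen sit on the α face, so H5 and H6 are antiperiplanar. The sensitive groups are the tertiary alcohol (dehydration), the ester oxygen β to it (elimination across C5–C6 under base) and the trisubstituted alkene, which must stay out of conjugation in every intermediate. The main difficulty is C5, which lies between two fully substituted carbons and must carry its hydrogen on the concave face of the bicycle. A second difficulty is C1, a quaternary centre with no heteroatom next to it. The strategy rests on one observation: ring atoms C6, C1, C10, C9, C8 and C7, with oxygen on C6 and methyls on C1 and C8, are the six ring carbons of 2,5-dimethylanisole 1, C5 is a single carbon to be inserted between the oxygen-bearing carbon and its methyl-bearing neighbour, and after dearomatisation the arene also supplies the C8=C9 alkene in its final position.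

## Retrosynthetic reasoning

The ester C–O bond is cut first: 24 comes from diol 22 and acyl chloride 23. This is the only bond whose formation needs no stereocontrol, and a secondary hydroxyl can be acylated beside a tertiary one, so no protecting group is needed.

The C4–isopropyl bond is cut next: 22 comes from hydroxy ketone 20 and the isopropyl nucleophile derived from 21. A ketone at C4 is chosen because in the trans-fused bicycle the C1 methyl and the C5–C6 bond shield its β face, so addition from the α face should set C4 as required. The forward step must add a secondary carbanion to a hindered, enolisable β-hydroxy ketone without enolisation or retro-aldol cleavage.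

The C6–O and C5–H bonds are traced back together: 20 comes from epoxy ketone 18 by reductive cleavage of the C5–O bond. This keeps the C6–O bond, set earlier, and leaves C5 as an enolisable centre that can settle into the trans ring fusion through its cis-fused epimer 19. Epoxide 18 is traced to epoxy alcohol 17 and allylic alcohol 16 rather than directly to enone 15. The two faces of 15 differ only in a methyl group against a ring methylene at C1, so an undirected epoxidation would be poorly selective, whereas a hydroxyl on the α face of C4 can deliver the oxygen. Alcohol 16 comes from enone 15 by reagent-controlled reduction.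

The C4–C5 bond of the five-membered ring is cut: 15 comes through alcohol 14 from bromo aldehyde 13. The carbon–bromine bond on C5 is the nucleophilic partner and the aldehyde carbon C4 the electrophile. This uses the halogen that the ring expansion leaves on C5 and places the new alkene at C5=C6, conjugated to C4, where the C6 oxygen is needed later.

One carbon is removed from the chain: 13 comes from aldehyde 10 and phosphonium salt 11, and 10 from ester 9. The two-carbon arm of 9 is what a [3,3] shift delivers, so the third carbon is added separately.

The C1–C2 bond is cut: 9 comes from allylic alcohol 6 and orthoester 7 through ketene acetal 8. The rearrangement is suprafacial on the ring, so it carries the configuration of the C6 carbinol to the quaternary C1 and moves the alkene to C5=C6 with bromine still on C5. Alcohol 6 comes from ketone 5 by catalytic enantioselective reduction, for which a bromoalkenyl ketone is a favourable substrate.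

The key disconnection removes C5: 5 comes from diene 2 and the one carbon of 3, through cyclopropane 4. Both new bonds (C5–C6 and C5–C1) are formed on the enol ether double bond of 2, and opening of the three-membered ring gives the seven-membered ring with a ketone on C6, bromine on C5 and C1 as the β-carbon. Diene 2 is one reduction away from arene 1.

## Alternatives that were turned down

Alternative 1: The five-membered ring is cut at C1–C5. Forward, ketone A2, made from (S)-citronellol A3, is treated with Me3SiC(Li)N2. The alkylidene carbene so formed inserts its carbene carbon (C5) into the tertiary C1–H bond with retention and gives cyclopentene A1.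
- For: C1 is taken from the chiral pool without a catalyst or a chirality-transfer step, which is stronger than the chosen route on that point. The isopropyl group is in place and A1 is reached quickly.
- Against: A1 holds only the five-membered ring. The two-carbon arm must be extended by four carbons, and the seven-membered ring must then be closed onto the trisubstituted C4=C5 alkene. The C4 hydroxyl, the trans C5 hydrogen, the C6 oxygen and the C8=C9 alkene all remain to be set, so the step count after the key step is higher.
- Comparison: the chosen strategy delivers all seven ring carbons, both methyls and the alkene in two steps from an arene and leaves C5 and C6 functionalised. It pays for this with a catalytic reduction and a sigmatropic relay to reach C1.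

Alternative 2: Bonds C1–C5 and C1–C10 are cut. Forward, diazoketone A5 is decomposed by Rh2(OAc)4 or by Cu(MeCN)4PF6 with a chiral bisoxazoline ligand. The carbene adds to the ipso and free ortho carbons of the arene, and the norcaradiene opens to cycloheptatriene A4.
- For: both rings and the quaternary C1 are formed in one step, and the C4 carbinol with its isopropyl group is installed on a simple aromatic precursor. In bond-forming economy this is stronger than the chosen route.
- Against: the carbene carbon is fully substituted, so 1,2-hydride shift to an enone competes. Control of C1 relative to the existing C4 centre depends on diastereoselection for a substrate class that is difficult for asymmetric catalysts. A4 is at the wrong oxidation level: three ring alkenes and a C2 ketone must be reduced to leave only C8=C9, with C5–H and C6–O still to be set.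
- Comparison: the chosen strategy has the final unsaturation pattern from the Birch step onward and needs no selective reductions, at the cost of annulating the five-membered ring stepwise.

Alternative 3: Bonds C5–C1 and C9–C10 are formed, and the cyclobutanol bond C5–C9 is then cleaved. Forward, irradiation of the enol form of diketone A7 gives the [2+2] adduct, and retro-aldol opening expands the cyclopentanone to dione A6.
- For: both rings, a C4 ketone and an epimerisable C5 result from one operation without metals. In steps to the bicyclic core this is stronger than the chosen route.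
- Against: C6 in A6 is an unactivated methylene, so its oxygen would have to come from dehydrogenation and enone chemistry with a second ketone present. The C9 ketone must be converted regioselectively into the C8=C9 alkene. The absolute configuration at C1 depends on facial control by a remote, epimerisable methyl-bearing carbon.
- Comparison: the chosen strategy has the alkene fixed from the arene, an alkene at C5=C6 conjugated to C4 for oxygenation, and absolute control from a catalytic reduction.

Key step: step 2

## Route

Step 1
Reactants: 1 2,5-dimethylanisole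
Product: 2 1-methoxy-2,5-dimethylcyclohexa-1,4-diene
Conditions: Li, liquid NH3, THF, t-BuOH, −78 to −33 °C; then NH4Cl
Reagents that add atoms: none
Why: Birch reduction: the ring is protonated so that the methoxy group and both methyl groups stay on the two non-conjugated double bonds, and t-BuOH with a non-acidic work-up should keep the enol ether unconjugated and unhydrolysed; no stereocentre is formed.

Step 2
Reactants: 2 1-methoxy-2,5-dimethylcyclohexa-1,4-diene; 3 bromoform
Product: 5 2-bromo-3,6-dimethylcyclohepta-2,5-dien-1-one, via dibromocyclopropane 4 (not isolated)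
Conditions: CHBr3 (1.05 equiv), KOt-Bu (1.1 equiv), pentane, −30 to 0 °C; filter cold; then PhMe, solid CaCO3, 20 to 50 °C
Reagents that add atoms: bromoform, BrC(Br)Br
Why: α-Elimination of HBr from bromoform gives singlet dibromocarbene, an electrophile that should add in a concerted [2+1] cheletropic step to the most electron-rich π bond of 2, the tetrasubstituted enol ether, so that the carbene carbon (C5) is bonded to both C6 and C1 in cyclopropane 4. After the base is filtered off, gentle warming ionises the bromide that is syn to the six-membered ring while the shared C6–C1 bond opens in a two-electron disrotatory electrocyclic process pushed by the methoxy oxygen; the seven-membered ring therefore arises by ring enlargement and not by a cyclisation. The resulting cation is an O-methyl oxocarbenium ion, which bromide should demethylate by SN2 attack at the methyl group to give ketone 5 and bromomethane. The closest known reaction type is the dihalocarbene ring expansion of Birch-derived 1-methoxycyclohexa-1,4-dienes and other enol ethers to 2-halocycloheptenones and tropones. Product 5 has no stereocentre and the two of racemic 4 are destroyed, so no stereocontrol is needed. Site selectivity rests on the difference between an oxygen-substituted tetrasubstituted alkene and a trisubstituted alkyl alkene, together with the use of about one equivalent of carbene. The regiochemistry is fixed because only the methoxy-bearing terminus can become the carbonyl, which leaves bromine on C5 and the methyl-bearing C1 as the β-carbon. Loss of HBr to the dimethyltropone is held back by removing KOt-Bu before the opening and by running the opening neutral, aprotic and at moderate temperature.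

Step 3
Reactants: 5 2-bromo-3,6-dimethylcyclohepta-2,5-dien-1-one
Product: 6 (1S)-2-bromo-3,6-dimethylcyclohepta-2,5-dien-1-ol
Conditions: (R)-1-methyl-3,3-diphenyltetrahydro-1H,3H-pyrrolo[1,2-c][1,3,2]oxazaborole (15 mol %), catecholborane, PhMe, −78 °C; then MeOH, aq NaOH
Reagents that add atoms: none
Why: Corey–Bakshi–Shibata reduction: the ketone should bind to the catalyst with the bromoalkenyl arm as the large substituent and receive hydride on one face, giving the (S)-carbinol (C6); catecholborane at −78 °C does not hydroborate the trisubstituted alkene.

Step 4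
Reactants: 6 (1S)-2-bromo-3,6-dimethylcyclohepta-2,5-dien-1-ol; 7 triethyl orthoacetate
Product: 9 ethyl 2-[(1S)-2-bromo-1,5-dimethylcyclohepta-2,5-dien-1-yl]acetate, via ketene acetal 8 (not isolated)
Conditions: MeC(OEt)3 (excess), EtCO2H (5 mol %), 135 °C, EtOH distilled off
Reagents that add atoms: triethyl orthoacetate, CCOC(C)(OCC)OCC
Why: Johnson–Claisen rearrangement: exchange with the orthoester and loss of ethanol give ketene acetal 8, whose [3,3] shift is suprafacial on the ring, so the new C1–C2 bond should form on the face that carried the C6–O bond and relay the C6 configuration to the quaternary C1; the alkene moves to C5=C6 and bromine stays on C5.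

Step 5
Reactants: 9 ethyl 2-[(1S)-2-bromo-1,5-dimethylcyclohepta-2,5-dien-1-yl]acetate
Product: 10 2-[(1S)-2-bromo-1,5-dimethylcyclohepta-2,5-dien-1-yl]acetaldehyde
Conditions: i-Bu2AlH (1.1 equiv), CH2Cl2, −78 °C; aq potassium sodium tartrate
Reagents that add atoms: none
Why: Partial reduction of an ester with i-Bu2AlH: the aluminium hemiacetal is stable at −78 °C and should release the aldehyde only on work-up; the alkenyl bromide and the alkenes are inert.

Step 6
Reactants: 10 2-[(1S)-2-bromo-1,5-dimethylcyclohepta-2,5-dien-1-yl]acetaldehyde; 11 (methoxymethyl)triphenylphosphonium chloride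
Product: 13 3-[(1R)-2-bromo-1,5-dimethylcyclohepta-2,5-dien-1-yl]propanal, via enol ether 12 (not isolated)
Conditions: MeOCH2PPh3Cl, KN(SiMe3)2, THF, 0 °C; then 2 M HCl, THF, 20 °C
Reagents that add atoms: (methoxymethyl)triphenylphosphonium chloride, COC[P+](c1ccccc1)(c1ccccc1)c1ccccc1.[Cl-]; water, O
Why: Wittig reaction with the methoxymethylene ylide gives enol ether 12, and acid hydrolysis should deliver the aldehyde extended by one carbon (C4); dilute acid at room temperature should not protonate the trisubstituted alkene or the alkenyl bromide, and the change of descriptor at C1 reflects priorities only.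

Step 7
Reactants: 13 3-[(1R)-2-bromo-1,5-dimethylcyclohepta-2,5-dien-1-yl]propanal
Product: 14 (3aR)-3a,6-dimethyl-1,2,3,3a,4,7-hexahydroazulen-1-ol (both C-1 epimers)
Conditions: CrCl2 (6 equiv), NiCl2 (5 mol %), DMF, 0.01 M, 25 to 50 °C
Reagents that add atoms: none
Why: Intramolecular Nozaki–Hiyama–Kishi reaction: zerovalent nickel formed in the flask should insert into the C5–Br bond, transmetalation gives the alkenylchromium species and this adds to the aldehyde in a 5-exo-trig closure of the C4–C5 bond; the reagent is not basic, so the enolisable aldehyde survives, and the uncontrolled carbinol centre is erased in step 8.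

Step 8
Reactants: 14 (3aR)-3a,6-dimethyl-1,2,3,3a,4,7-hexahydroazulen-1-ol (both C-1 epimers)
Product: 15 (3aR)-3a,6-dimethyl-3,3a,4,7-tetrahydroazulen-1(2H)-one
Conditions: Dess–Martin periodinane, NaHCO3, CH2Cl2, 0 to 20 °C
Reagents that add atoms: none
Why: Dess–Martin oxidation of a secondary allylic alcohol under buffered, non-basic conditions should converge both epimers on one enone and leave the skipped C5=C6 and C8=C9 alkenes unisomerised.

Step 9
Reactants: 15 (3aR)-3a,6-dimethyl-3,3a,4,7-tetrahydroazulen-1(2H)-one
Product: 16 (1R,3aR)-3a,6-dimethyl-1,2,3,3a,4,7-hexahydroazulen-1-ol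
Conditions: (S)-1-methyl-3,3-diphenyltetrahydro-1H,3H-pyrrolo[1,2-c][1,3,2]oxazaborole (20 mol %), catecholborane, PhMe, −78 °C; then MeOH, aq NaOH
Reagents that add atoms: none
Why: Corey–Bakshi–Shibata reduction under catalyst control: the fully substituted alkenyl carbon C5 is the large substituent and C3H2 the small one, so the (S)-catalyst should give the (1R)-alcohol, with the C4 hydroxyl on the α face, trans to the C1 methyl; at −78 °C the catalysed 1,2-reduction should outrun conjugate reduction by catecholborane.

Step 10
Reactants: 16 (1R,3aR)-3a,6-dimethyl-1,2,3,3a,4,7-hexahydroazulen-1-ol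
Product: 17 (1R,3aR,8S,8aS)-8,8a-epoxy-3a,6-dimethyl-1,2,3,3a,4,7,8,8a-octahydroazulen-1-ol
Conditions: VO(acac)2 (5 mol %), t-BuOOH, PhMe, 0 to 20 °C
Reagents that add atoms: tert-butyl hydroperoxide, CC(C)(C)OO
Why: Hydroxyl-directed epoxidation: the vanadium alkoxide of the allylic alcohol should transfer the peroxide oxygen to the face of C5=C6 on which the hydroxyl sits (O–C4–C5=C6 dihedral near 60°), which fixes the C5–O and C6–O bonds as α; the isolated C8=C9 alkene has no directing group and should not react.

Step 11
Reactants: 17 (1R,3aR,8S,8aS)-8,8a-epoxy-3a,6-dimethyl-1,2,3,3a,4,7,8,8a-octahydroazulen-1-ol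
Product: 18 (3aR,8S,8aR)-8,8a-epoxy-3a,6-dimethyl-2,3,3a,4,7,8-hexahydroazulen-1(8aH)-one
Conditions: Dess–Martin periodinane, NaHCO3, CH2Cl2, 0 to 20 °C
Reagents that add atoms: none
Why: Dess–Martin oxidation of the secondary alcohol next to the epoxide; the neutral conditions should leave the epoxide and the configuration at C5 and C6 untouched.

Step 12
Reactants: 18 (3aR,8S,8aR)-8,8a-epoxy-3a,6-dimethyl-2,3,3a,4,7,8-hexahydroazulen-1(8aH)-one
Product: 20 (3aR,8S,8aS)-8-hydroxy-3a,6-dimethyl-2,3,3a,4,7,8-hexahydroazulen-1(8aH)-one, via cis-fused epimer 19 (not isolated)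
Conditions: SmI2 (2.2 equiv), THF–MeOH, −78 °C; aq NH4Cl; then 1,8-diazabicyclo[5.4.0]undec-7-ene (10 mol %), PhMe, 0 to 20 °C
Reagents that add atoms: none
Why: Reductive opening of an α,β-epoxy ketone with SmI2: two single-electron transfers cleave the C5–O bond next to the carbonyl and keep the C6–O bond with its α configuration; the samarium enolate is protonated at C5 by methanol, probably mainly on the convex β face to give cis-fused 19, and the amidine base should then equilibrate this enolisable centre to trans-fused 20, in which C4 and the C6 hydroxyl are both equatorial on the seven-membered ring and H5 and H6 are antiperiplanar.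

Step 13
Reactants: 20 (3aR,8S,8aS)-8-hydroxy-3a,6-dimethyl-2,3,3a,4,7,8-hexahydroazulen-1(8aH)-one; 21 isopropylmagnesium chloride
Product: 22 (3R,3aS,4S,8aR)-6,8a-dimethyl-3-(propan-2-yl)-1,2,3,3a,4,5,8,8a-octahydroazulene-3,4-diol
Conditions: i-PrMgCl (3 equiv), CeCl3 (3 equiv, dried), THF, −78 to −40 °C; aq NH4Cl
Reagents that add atoms: isopropylmagnesium chloride, CC(C)[Mg]Cl
Why: 1,2-Addition of an organocerium reagent, which is nucleophilic but weakly basic and should add to the hindered, enolisable β-hydroxy ketone instead of deprotonating it; in trans-fused 20 the β face of the carbonyl is screened by the C1 methyl and the C5–C6 bond, so isopropyl should enter from the α face and the new hydroxyl should be β.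

Step 14
Reactants: 22 (3R,3aS,4S,8aR)-6,8a-dimethyl-3-(propan-2-yl)-1,2,3,3a,4,5,8,8a-octahydroazulene-3,4-diol; 23 3,4-dimethoxybenzoyl chloride
Product: 24 (3R,3aS,4S,8aR)-3-hydroxy-6,8a-dimethyl-3-(propan-2-yl)-1,2,3,3a,4,5,8,8a-octahydroazulen-4-yl 3,4-dimethoxybenzoate
Conditions: 3,4-(MeO)2C6H3COCl, Et3N, 4-(dimethylamino)pyridine (10 mol %), CH2Cl2, 0 to 20 °C
Reagents that add atoms: 3,4-dimethoxybenzoyl chloride, COc1ccc(C(=O)Cl)cc1OC
Why: Acylation with an acid chloride under nucleophilic catalysis: the secondary C6 hydroxyl should be esterified while the tertiary C4 hydroxyl is too hindered to react, and no stereocentre is touched.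

## Compound list

1 | 2,5-dimethylanisole (2-methoxy-1,4-dimethylbenzene) | COc1cc(C)ccc1C | starting material
2 | 1-methoxy-2,5-dimethylcyclohexa-1,4-diene | COC1=C(C)CC=C(C)C1 | intermediate
3 | bromoform | BrC(Br)Br | starting material
4 | rac-7,7-dibromo-1-methoxy-3,6-dimethylbicyclo[4.1.0]hept-3-ene (cis-fused, one enantiomer drawn) | CO[C@]12CC(C)=CC[C@@]1(C)C2(Br)Br | intermediate (not isolated)
5 | 2-bromo-3,6-dimethylcyclohepta-2,5-dien-1-one | CC1=CCC(C)=C(Br)C(=O)C1 | intermediate
6 | (1S)-2-bromo-3,6-dimethylcyclohepta-2,5-dien-1-ol | O[C@H]1CC(C)=CCC(C)=C1Br | intermediate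
7 | triethyl orthoacetate | CCOC(C)(OCC)OCC | starting material
8 | (7S)-1-bromo-7-[(1-ethoxyethenyl)oxy]-2,5-dimethylcyclohepta-1,4-diene | CCOC(=C)O[C@H]1CC(C)=CCC(C)=C1Br | intermediate (not isolated)
9 | ethyl 2-[(1S)-2-bromo-1,5-dimethylcyclohepta-2,5-dien-1-yl]acetate | CCOC(=O)C[C@]1(C)CC=C(C)CC=C1Br | intermediate
10 | 2-[(1S)-2-bromo-1,5-dimethylcyclohepta-2,5-dien-1-yl]acetaldehyde | O=CC[C@]1(C)CC=C(C)CC=C1Br | intermediate
11 | (methoxymethyl)triphenylphosphonium chloride | COC[P+](c1ccccc1)(c1ccccc1)c1ccccc1.[Cl-] | starting material
12 | (7S)-1-bromo-7-(3-methoxyprop-2-en-1-yl)-4,7-dimethylcyclohepta-1,4-diene (E/Z mixture) | COC=CC[C@]1(C)CC=C(C)CC=C1Br | intermediate (not isolated)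
13 | 3-[(1R)-2-bromo-1,5-dimethylcyclohepta-2,5-dien-1-yl]propanal | O=CCC[C@]1(C)CC=C(C)CC=C1Br | intermediate
14 | (3aR)-3a,6-dimethyl-1,2,3,3a,4,7-hexahydroazulen-1-ol (both C-1 epimers) | OC1CC[C@]2(C)CC=C(C)CC=C12 | intermediate
15 | (3aR)-3a,6-dimethyl-3,3a,4,7-tetrahydroazulen-1(2H)-one | O=C1CC[C@]2(C)CC=C(C)CC=C12 | intermediate
16 | (1R,3aR)-3a,6-dimethyl-1,2,3,3a,4,7-hexahydroazulen-1-ol | O[C@@H]1CC[C@]2(C)CC=C(C)CC=C12 | intermediate
17 | (1R,3aR,8S,8aS)-8,8a-epoxy-3a,6-dimethyl-1,2,3,3a,4,7,8,8a-octahydroazulen-1-ol | O[C@@H]1CC[C@]2(C)CC=C(C)C[C@@H]3O[C@]123 | intermediate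
18 | (3aR,8S,8aR)-8,8a-epoxy-3a,6-dimethyl-2,3,3a,4,7,8-hexahydroazulen-1(8aH)-one | O=C1CC[C@]2(C)CC=C(C)C[C@@H]3O[C@]123 | intermediate
19 | (3aR,8S,8aR)-8-hydroxy-3a,6-dimethyl-2,3,3a,4,7,8-hexahydroazulen-1(8aH)-one (cis-fused) | O[C@H]1CC(C)=CC[C@@]2(C)CCC(=O)[C@@H]12 | intermediate (not isolated)
20 | (3aR,8S,8aS)-8-hydroxy-3a,6-dimethyl-2,3,3a,4,7,8-hexahydroazulen-1(8aH)-one (trans-fused) | O[C@H]1CC(C)=CC[C@@]2(C)CCC(=O)[C@H]12 | intermediate
21 | isopropylmagnesium chloride | CC(C)[Mg]Cl | starting material
22 | (3R,3aS,4S,8aR)-6,8a-dimethyl-3-(propan-2-yl)-1,2,3,3a,4,5,8,8a-octahydroazulene-3,4-diol | O[C@H]1CC(C)=CC[C@@]2(C)CC[C@@](O)(C(C)C)[C@H]12 | intermediate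
23 | 3,4-dimethoxybenzoyl chloride | COc1ccc(C(=O)Cl)cc1OC | starting material
24 | (3R,3aS,4S,8aR)-3-hydroxy-6,8a-dimethyl-3-(propan-2-yl)-1,2,3,3a,4,5,8,8a-octahydroazulen-4-yl 3,4-dimethoxybenzoate | COc1ccc(C(=O)O[C@H]2CC(C)=CC[C@@]3(C)CC[C@@](O)(C(C)C)[C@H]23)cc1OC | target

## Step count and least certain steps

Total: 14 steps. Longest linear sequence: 14 steps, from 1 to 24; the route is fully linear.

**Step 2 (key step).**
- What may go wrong: loss of HBr with aromatisation to the dimethyltropone, or migration of the skipped alkenes into conjugation. The C7 hydrogens of 5 are both α to the ketone and allylic, so traces of base or of HBr formed by proton loss from the cation start this drift.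
- Fallback: setting out from 4, kept cold in pentane, ionisation is assisted with AgBF4 and 2,6-lutidine in methanol at −20 °C. Methanol captures the oxocarbenium ion and gives 1-bromo-7,7-dimethoxy-2,5-dimethylcyclohepta-1,4-diene F1, a ketal that cannot enolise and can be purified. Hydrolysis with oxalic acid on wet silica gel in CH2Cl2 returns to the route at 5, immediately before step 3.

**Step 12.**
- What may go wrong: protonation on the convex face gives the cis-fused epimer, and the equilibrium may not lie far enough on the trans side. The base needed for equilibration may also cause β-elimination of water or retro-aldol opening. If the C5 epimer is carried forward, the facial preference at C4 in step 13 is lost as well.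
- Fallback: the ring-fusion hydrogen is delivered by a stereospecific 1,2-hydride shift instead of by protonation. Setting out from 15, reduction with the (R)-oxazaborolidine of step 3 and catecholborane gives the epimeric alcohol (1S,3aR)-3a,6-dimethyl-1,2,3,3a,4,7-hexahydroazulen-1-ol F2. VO(acac)2 and t-BuOOH then give the β-epoxy alcohol (1S,3aR,8R,8aR)-8,8a-epoxy-3a,6-dimethyl-1,2,3,3a,4,7,8,8a-octahydroazulen-1-ol F3, and Et3SiCl with imidazole gives its triethylsilyl ether F4. Et3SiOTf with 2,6-di-tert-butyl-4-methylpyridine in CH2Cl2 at −78 °C triggers a semipinacol rearrangement: the C4 hydrogen, anti to the breaking C5–O bond, migrates to the α face of C5, C4 becomes the ketone and the silyl group passes to the C6 oxygen, which gives the trans-fused β-silyloxy ketone F5 with the C6 oxygen β. Addition of i-PrMgCl and CeCl3 from the α face gives the tertiary alcohol F6, dilute HCl in THF frees the 6-epimeric diol F7, and Dess–Martin oxidation of its secondary hydroxyl gives the hydroxy ketone F8. Me4NBH(OAc)3 in AcOH–MeCN at −20 °C, bound to the β-oriented C4 hydroxyl, delivers hydride to the β face of the C6 carbonyl and returns to the route at 22, immediately before step 14.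

**Step 4.**
- What may go wrong: ionisation of the allylic alcohol or of its orthoester under acid at 135 °C, with elimination to a bromocycloheptatriene or loss of configuration before the rearrangement.
- Fallback: setting out from 6, acetylation (Ac2O, pyridine) gives (1S)-2-bromo-3,6-dimethylcyclohepta-2,5-dien-1-yl acetate F9. Ireland–Claisen rearrangement (LiN(i-Pr)2, Me3SiCl, THF, −78 °C, then warming to reflux, then dilute acid) gives 2-[(1S)-2-bromo-1,5-dimethylcyclohepta-2,5-dien-1-yl]acetic acid F10 under base and without acid catalysis. Alkylation with EtI and K2CO3 in DMF returns to the route at 9.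

**Step 7.**
- What may go wrong: slow insertion of nickel into the hindered alkenyl bromide, so that reductive coupling of the aldehyde, reduction of the aldehyde or protodebromination takes over.
- Fallback: setting out from 13, oxidation with NaClO2, NaH2PO4 and 2-methylbut-2-ene gives 3-[(1R)-2-bromo-1,5-dimethylcyclohepta-2,5-dien-1-yl]propanoic acid F11. Coupling with MeNHOMe·HCl (carbodiimide, Et3N) gives 3-[(1R)-2-bromo-1,5-dimethylcyclohepta-2,5-dien-1-yl]-N-methoxy-N-methylpropanamide F12. Bromine–lithium exchange with t-BuLi (2 equiv, THF, −78 °C) and attack of the alkenyllithium on the amide returns to the route at 15, replacing steps 7 and 8.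

**Step 13.**
- What may go wrong: transfer of a β-hydrogen from the isopropyl reagent (reduction of the ketone), enolisation with loss of the C5 configuration, or retro-aldol opening of the cerium alkoxide. All three arise because the carbonyl is flanked by a tertiary carbon next to a quaternary one.
- Fallback: setting out from 20, the smaller sp2 nucleophile CH2=C(CH3)MgBr with CeCl3, which has no β-hydrogen to transfer, gives (3S,3aS,4S,8aR)-6,8a-dimethyl-3-(prop-1-en-2-yl)-1,2,3,3a,4,5,8,8a-octahydroazulene-3,4-diol F13. Hydrogenation with RhCl(PPh3)3 and H2 in benzene, which reduces the 1,1-disubstituted alkene in preference to the trisubstituted ring alkene, returns to the route at 22.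

## Further compounds

F1 | step 2 | 1-bromo-7,7-dimethoxy-2,5-dimethylcyclohepta-1,4-diene | COC1(OC)CC(C)=CCC(C)=C1Br
F2 | step 12 | (1S,3aR)-3a,6-dimethyl-1,2,3,3a,4,7-hexahydroazulen-1-ol | O[C@H]1CC[C@]2(C)CC=C(C)CC=C12
F3 | step 12 | (1S,3aR,8R,8aR)-8,8a-epoxy-3a,6-dimethyl-1,2,3,3a,4,7,8,8a-octahydroazulen-1-ol | O[C@H]1CC[C@]2(C)CC=C(C)C[C@H]3O[C@@]123
F4 | step 12 | O-triethylsilyl ether of F3 | CC[Si](CC)(CC)O[C@H]1CC[C@]2(C)CC=C(C)C[C@H]3O[C@@]123
F5 | step 12 | (3aR,8R,8aS)-3a,6-dimethyl-8-[(triethylsilyl)oxy]-2,3,3a,4,7,8-hexahydroazulen-1(8aH)-one | CC[Si](CC)(CC)O[C@@H]1CC(C)=CC[C@@]2(C)CCC(=O)[C@H]12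
F6 | step 12 | 4-O-triethylsilyl ether of F7 (azulene numbering) | CC[Si](CC)(CC)O[C@@H]1CC(C)=CC[C@@]2(C)CC[C@@](O)(C(C)C)[C@H]12
F7 | step 12 | (3R,3aS,4R,8aR)-6,8a-dimethyl-3-(propan-2-yl)-1,2,3,3a,4,5,8,8a-octahydroazulene-3,4-diol | O[C@@H]1CC(C)=CC[C@@]2(C)CC[C@@](O)(C(C)C)[C@H]12
F8 | step 12 | (3R,3aR,8aR)-3-hydroxy-6,8a-dimethyl-3-(propan-2-yl)-2,3,3a,5,8,8a-hexahydroazulen-4(1H)-one | O=C1CC(C)=CC[C@@]2(C)CC[C@@](O)(C(C)C)[C@H]12
F9 | step 4 | (1S)-2-bromo-3,6-dimethylcyclohepta-2,5-dien-1-yl acetate | CC(=O)O[C@H]1CC(C)=CCC(C)=C1Br
F10 | step 4 | 2-[(1S)-2-bromo-1,5-dimethylcyclohepta-2,5-dien-1-yl]acetic acid | OC(=O)C[C@]1(C)CC=C(C)CC=C1Br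
F11 | step 7 | 3-[(1R)-2-bromo-1,5-dimethylcyclohepta-2,5-dien-1-yl]propanoic acid | OC(=O)CC[C@]1(C)CC=C(C)CC=C1Br
F12 | step 7 | 3-[(1R)-2-bromo-1,5-dimethylcyclohepta-2,5-dien-1-yl]-N-methoxy-N-methylpropanamide | CON(C)C(=O)CC[C@]1(C)CC=C(C)CC=C1Br
F13 | step 13 | (3S,3aS,4S,8aR)-6,8a-dimethyl-3-(prop-1-en-2-yl)-1,2,3,3a,4,5,8,8a-octahydroazulene-3,4-diol | O[C@H]1CC(C)=CC[C@@]2(C)CC[C@@](O)(C(C)=C)[C@H]12
A1 | alternative 1 | (R)-tert-butyl[2-(3-isopropyl-1-methylcyclopent-2-en-1-yl)ethoxy]dimethylsilane | CC(C)C1=C[C@@](C)(CCO[Si](C)(C)C(C)(C)C)CC1
A2 | alternative 1 | (6S)-8-[(tert-butyldimethylsilyl)oxy]-2,6-dimethyloctan-3-one | CC(C)C(=O)CC[C@H](C)CCO[Si](C)(C)C(C)(C)C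
A3 | alternative 1 | (S)-citronellol | C[C@@H](CCC=C(C)C)CCO
A4 | alternative 2 | 3-isopropyl-4-methoxy-6,8a-dimethyl-3-[(trimethylsilyl)oxy]-3,8a-dihydroazulen-1(2H)-one (configured as in the SMILES) | COC1=C2[C@](O[Si](C)(C)C)(C(C)C)CC(=O)[C@]2(C)C=CC(C)=C1
A5 | alternative 2 | (5R)-2-diazo-5-(2-methoxy-4-methylphenyl)-6-methyl-5-[(trimethylsilyl)oxy]heptan-3-one | CC(=[N+]=[N-])C(=O)C[C@@](O[Si](C)(C)C)(C(C)C)c1ccc(C)cc1OC
A6 | alternative 3 | 3a,6-dimethyloctahydroazulene-1,5-dione (C3a and C6 configured as in the SMILES, ring-fusion CH unassigned) | C[C@@H]1CCC2C(=O)CC[C@]2(C)CC1=O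
A7 | alternative 3 | (2R)-2-methyl-5-(4-methylpent-4-enoyl)cyclopentan-1-one | C[C@@H]1CCC(C(=O)CCC(C)=C)C1=O
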